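C1 is the carbinol carbon, C14≡C15–C16≡C17 the diyne, C18–C21 the tether, and C21 sits on furan C2. The retrosynthesis cuts, in order: the O–Si bond of a silyl ether, the C13–C14 bond, the C14≡C15 π bond (back to a Z methyl enol ether, a masked alkyne), C17–C18, C21–furan C2, and C2–C3.
C14–C21 half: furan is lithiated and alkylated to 2-(4-bromobutyl)furan, which alkylates lithiated (Z)-1-methoxybut-1-en-3-yne. C1–C13 half: 11-bromoundec-1-ene is extended by oxirane and silylated to a terminal alkene.
Union in one operation: the enol ether is unmasked to a lithium diynide, the alkene is hydroborated, the two meet as a borate, and iodine drives C13 from boron onto C14. Desilylation ends the route.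
Enabling feature: the diyne terminus C14 is an sp carbon that can be made as a carbanion, bind boron and accept a migrating group. It stands next to C13, the end of an unbranched chain, which maps onto the terminal carbon of an alkene C12=C13 by anti-Markovnikov hydroboration. The 2-alkylfuran ring should tolerate these reagents.
Helpers and their removal: the methoxy group on C14 leaves as methoxide in step 5, the bis(3-methylbutan-2-yl)boron on C13 leaves as the iodoborane in step 5, and the tert-butyldimethylsilyl group on oxygen leaves in step 6.
Stereochemistry: the target has no stereocentre and no stereogenic double bond. The only stereo-element on the way is the Z enol ether bought with the reagent, which places H and OMe anti for the elimination and then vanishes.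

Key step: step 5

Remark: (Z)-1-methoxybut-1-en-3-yne is taken as commercial; it is supplied as a solution in aqueous methanol, from which it is extracted, dried and distilled before use.

Step 1
Reactants: 1 furan; 2 1,4-dibromobutane
Product: 4 2-(4-bromobutyl)furan, via furan-2-yllithium 3 (not isolated)
Conditions: n-BuLi (1.0 equiv), THF, −78 to 0 °C; then transferred into 2 (3 equiv), THF, −78 °C to rt
Reagents that add atoms: none
Why: Furan is deprotonated at C2, the position next to oxygen, and the resulting heteroaryllithium displaces one bromide of the dibromide in an SN2 alkylation, the excess of 2 holding back the second substitution.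

Step 2
Reactants: 5 (Z)-1-methoxybut-1-en-3-yne; 4 2-(4-bromobutyl)furan
Product: 7 2-[(7Z)-8-methoxyoct-7-en-5-yn-1-yl]furan, via lithium methoxyenynide 6 (not isolated)
Conditions: n-BuLi (1.0 equiv), THF, −78 °C; then 4, DMPU, −78 °C to rt
Reagents that add atoms: none
Why: The terminal alkyne C–H is the most acidic site of 5, and the lithium acetylide should undergo SN2 alkylation with the primary bromide in the dipolar cosolvent (acetylide alkylation), while one equivalent of base at low temperature leaves the Z enol ether intact.

Step 3
Reactants: 8 11-bromoundec-1-ene; 9 oxirane
Product: 11 tridec-12-en-1-ol, via undec-10-en-1-ylmagnesium bromide 10 (not isolated)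
Conditions: Mg, THF, rt to 40 °C; then 9 (THF solution), CuI (10 mol %), −30 to 0 °C; then 1 M HCl
Reagents that add atoms: none
Why: Copper-catalysed opening of oxirane by the primary Grignard reagent (two-carbon homologation) should give the primary alcohol and leave the terminal alkene untouched.

Step 4
Reactants: 11 tridec-12-en-1-ol
Product: 12 tert-butyldimethyl(tridec-12-en-1-yloxy)silane
Conditions: TBSCl, imidazole, DMF, rt
Reagents that add atoms: tert-butyldimethylsilyl chloride (TBSCl), CC(C)(C)[Si](C)(C)Cl
Why: Imidazole-promoted silylation of the primary alcohol removes the hydroxyl proton, which would otherwise destroy the borane and the diynide of step 5.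

Step 5
Reactants: 12 tert-butyldimethyl(tridec-12-en-1-yloxy)silane; 7 2-[(7Z)-8-methoxyoct-7-en-5-yn-1-yl]furan
Product: 17 tert-butyl{[21-(furan-2-yl)henicosa-14,16-diyn-1-yl]oxy}dimethylsilane, via alkyldisiamylborane 13 (not isolated), via lithium diynide 14 (not isolated), via lithium alkynylborate 15 (not isolated), via iodoalkenylborane 16 (not isolated)
Conditions: flask A: BH3·THF (1.1 equiv), 2-methylbut-2-ene (2.2 equiv), THF, 0 °C, then 12 (1.15 equiv), 0 °C to rt; flask B: 7 (1.0 equiv), LiN(iPr)2 (2.1 equiv), THF, −78 to −25 °C; A added to B at −78 °C, then 0 °C; I2 (1.1 equiv), THF, −78 °C to rt; then NaOH, H2O2, H2O, 0 °C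
Reagents that add atoms: none
Why: LiN(iPr)2 removes the vinylic C15–H of 7, which the Z geometry holds anti to the methoxy group on C14, methoxide leaves, and the second equivalent of base takes the new terminal C14–H to give diynide 14, which adds through C14 to the vacant boron orbital of borane 13 (itself formed by anti-Markovnikov syn addition of the B–H bond of disiamylborane to C12=C13 of 12) to give borate 15. Iodine attacks the boron-activated triple bond of 15 at C15, the C13 methylene migrates with its electron pair from boron to C14 (1,2-metallate shift, the event that forms the C13–C14 bond) to give iodoalkenylborane 16, and 16 loses iodobis(3-methylbutan-2-yl)borane to restore the C14≡C15 triple bond. The closest known reaction type is the iodine-induced alkyl transfer in lithium 1-alkynyltriorganoborates, the alkyne counterpart of the Zweifel olefination, fed here by the known conversion of (Z)-methoxyenynes into lithium diynides with two equivalents of amide base. No ring is closed and no stereocentre is formed, and the geometry of 16 is of no consequence because both boron and iodine are lost. The step needs migration of the primary chain in preference to a 3-methylbutan-2-yl group, which the low migratory aptitude of the hindered secondary groups should secure (a product of wrong-group transfer would lack the silyl ether chain and should separate easily), and it needs boron on C13 only, which the bulk of disiamylborane on a monosubstituted alkene should secure. It also needs iodine to be consumed by the borate and not by the furan or by free diynide, which the high nucleophilicity of the ate complex at −78 °C and the slight excess of 13 over 14 should secure; attack of iodine at C15 or at C17 would lead to the same diyne.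

Step 6
Reactants: 17 tert-butyl{[21-(furan-2-yl)henicosa-14,16-diyn-1-yl]oxy}dimethylsilane
Product: 18 21-(furan-2-yl)henicosa-14,16-diyn-1-ol
Conditions: Bu4NF, THF, 0 °C to rt
Reagents that add atoms: none
Why: Fluoride cleaves the Si–O bond (silyl ether deprotection driven by the strong Si–F bond) and should leave the internal diyne and the furan untouched.

Compound list
1 | furan | c1ccoc1 | starting material
2 | 1,4-dibromobutane | BrCCCCBr | starting material
3 | furan-2-yllithium | [Li]c1ccco1 | intermediate
4 | 2-(4-bromobutyl)furan | BrCCCCc1ccco1 | intermediate
5 | (Z)-1-methoxybut-1-en-3-yne | CO/C=C\C#C | starting material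
6 | [(3Z)-4-methoxybut-3-en-1-yn-1-yl]lithium (lithium methoxyenynide) | [Li]C#C/C=C\OC | intermediate
7 | 2-[(7Z)-8-methoxyoct-7-en-5-yn-1-yl]furan | CO/C=C\C#CCCCCc1ccco1 | intermediate
8 | 11-bromoundec-1-ene | C=CCCCCCCCCCBr | starting material
9 | oxirane | C1CO1 | starting material
10 | undec-10-en-1-ylmagnesium bromide | C=CCCCCCCCCC[Mg]Br | intermediate
11 | tridec-12-en-1-ol | C=CCCCCCCCCCCCO | intermediate
12 | tert-butyldimethyl(tridec-12-en-1-yloxy)silane | C=CCCCCCCCCCCCO[Si](C)(C)C(C)(C)C | intermediate
13 | {13-[(tert-butyldimethylsilyl)oxy]tridecyl}bis(3-methylbutan-2-yl)borane (configuration at the two B–CH carbons undefined, a mixture that does not reach the target) | CC(C)C(C)B(C(C)C(C)C)CCCCCCCCCCCCCO[Si](C)(C)C(C)(C)C | intermediate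
14 | [8-(furan-2-yl)octa-1,3-diyn-1-yl]lithium | [Li]C#CC#CCCCCc1ccco1 | intermediate
15 | lithium {13-[(tert-butyldimethylsilyl)oxy]tridecyl}[8-(furan-2-yl)octa-1,3-diyn-1-yl]bis(3-methylbutan-2-yl)borate | [Li+].CC(C)C(C)[B-](C(C)C(C)C)(CCCCCCCCCCCCCO[Si](C)(C)C(C)(C)C)C#CC#CCCCCc1ccco1 | intermediate
16 | {(14E)-1-[(tert-butyldimethylsilyl)oxy]-21-(furan-2-yl)-15-iodohenicos-14-en-16-yn-14-yl}bis(3-methylbutan-2-yl)borane (drawn as the isomer expected from migration anti to iodine, boron and iodine cis) | CC(C)C(C)B(C(C)C(C)C)/C(CCCCCCCCCCCCCO[Si](C)(C)C(C)(C)C)=C(\I)C#CCCCCc1ccco1 | intermediate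
17 | tert-butyl{[21-(furan-2-yl)henicosa-14,16-diyn-1-yl]oxy}dimethylsilane | CC(C)(C)[Si](C)(C)OCCCCCCCCCCCCCC#CC#CCCCCc1ccco1 | intermediate
18 | 21-(furan-2-yl)henicosa-14,16-diyn-1-ol | OCCCCCCCCCCCCCC#CC#CCCCCc1ccco1 | target

Total step count: 6. Longest linear sequence: 4 steps (8 to 11 to 12 to 17 to 18; the furan branch 1 to 4 to 7 to 17 to 18 is of equal length).

Steps most likely to fail

Step 5. What may go wrong: transfer of a 3-methylbutan-2-yl group from boron in place of the primary chain; incomplete capture of the diynide by the hindered borane in the presence of lithium methoxide and diisopropylamine, followed by direct iodination of free diynide; electrophilic iodination of the furan. The fallback makes the same bond by SN2 alkylation of the diynide in place of the boron-to-carbon shift. It sets out from 12 and 7 and comes back at 17. Borane 13, made from 12 as in step 5, is cleaved with I2 and NaOMe in MeOH/THF at 0 °C (base-promoted iodinolysis of the primary B–C bond) to give tert-butyl[(13-iodotridecyl)oxy]dimethylsilane F1. Diynide 14, made from 7 with LiN(iPr)2 (2.1 equiv) as in step 5, is then alkylated with F1 in THF/DMPU at −78 °C to rt, which should give 17.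

Step 2. What may go wrong: slow SN2 substitution with competing E2 loss of HBr from the bromide, and base-induced loss of methanol from the enol ether before the alkylation is complete. The fallback drops the enol-ether helper and builds the diyne from a four-carbon dihalide. It sets out from 4 and comes back at 14. 1,4-Dichlorobut-2-yne is treated with NaNH2 (3 equiv) in liquid NH3 at −40 °C (double dehydrochlorination and deprotonation) to give sodium buta-1,3-diyn-1-ide F2, which is alkylated in the same flask with bromide 4 to give 2-(octa-5,7-diyn-1-yl)furan F3. F3 is kept in solution and lithiated with n-BuLi (1 equiv, THF, −78 °C) to give diynide 14, which enters step 5 at the borate stage.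

Step 3. What may go wrong: opening of oxirane by bromide to a bromohydrin salt, and Wurtz-type homocoupling during Grignard formation. The fallback replaces the organomagnesium route by an ester enolate alkylation and reduction. It sets out from 8 and comes back at 11. tert-Butyl acetate is deprotonated with LiN(iPr)2 (THF, −78 °C) to give lithium 1-tert-butoxyethen-1-olate F4, which is alkylated with bromide 8 (DMPU, −78 °C to rt) to give tert-butyl tridec-12-enoate F5. Reduction of F5 with LiAlH4 (Et2O, 0 °C) should give alcohol 11.

Further compounds
F1 | step 5 | tert-butyl[(13-iodotridecyl)oxy]dimethylsilane | CC(C)(C)[Si](C)(C)OCCCCCCCCCCCCCI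
F2 | step 2 | sodium buta-1,3-diyn-1-ide | [Na]C#CC#C
F3 | step 2 | 2-(octa-5,7-diyn-1-yl)furan | C#CC#CCCCCc1ccco1
F4 | step 3 | lithium 1-tert-butoxyethen-1-olate | [Li]OC(=C)OC(C)(C)C
F5 | step 3 | tert-butyl tridec-12-enoate | C=CCCCCCCCCCCC(=O)OC(C)(C)C
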